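**Strategy.** Everything rests on cutting the C1–C2 bond of ring A (C1 the stereocentre, C2 the methyl-bearing olefinic carbon, C7 the benzylic CH2 leading to phenol ring B). A tertiary carbon flanked by a trisubstituted alkene carbon and a benzylic methylene is the signature of alkenylpalladium addition across a styrene followed by hydride quench at the benzylic position. One enantioselective reductive Heck cyclisation therefore closes ring A, places the C2=C3 olefin and sets C1. Its precursor is an achiral, acyclic (E)-styrene tethered through a gem-dimethyl chain to a (Z)-alkenyl iodide, with an aryl chloride kept for the later stilbene coupling. Resorcinol ring C arrives as silyl ethers, since thiolate rarely strips both methyls of a resorcinol dimethyl ether.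

Key step: step 7

Assumption: (R)-BINAP is written as the ligand that gives (S)-C1 (CIP order C2 > C6 > C7 > H). The sense of induction must be established on the first cyclisation, and the antipodal ligand is used if it proves opposite.

Remark: no structural error was found. The methyl ether on ring B is kept because a single anisole is cleaved reliably by thiolate under non-acidic conditions.

**Step 1**
Reactants: 1 5-chloro-2-methoxybenzaldehyde
Product: 2 (5-chloro-2-methoxyphenyl)methanol
Conditions: NaBH4, MeOH, 0 °C → rt
Reagents that add atoms: none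
Why: Borohydride reduction, in which hydride adds only to the aldehyde carbonyl while the aryl chloride and the methyl ether are inert.

**Step 2**
Reactants: 2 (5-chloro-2-methoxyphenyl)methanol
Product: 3 diethyl [(5-chloro-2-methoxyphenyl)methyl]phosphonate
Conditions: P(OEt)3 (3 equiv), ZnI2 (1.5 equiv), toluene, reflux
Reagents that add atoms: triethyl phosphite, CCOP(OCC)OCC
Why: Lewis-acid-mediated Michaelis–Arbuzov-type phosphonylation of a benzylic alcohol, in which transesterification gives the benzyl diethyl phosphite and ZnI2 ionises the C–O bond of this ortho-methoxy-stabilised benzylic position so that phosphorus recaptures carbon as the phosphonate.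

**Step 3**
Reactants: 3 diethyl [(5-chloro-2-methoxyphenyl)methyl]phosphonate; 4 2,2-dimethylpent-4-enal
Product: 5 4-chloro-2-[(1E)-3,3-dimethylhexa-1,5-dien-1-yl]-1-methoxybenzene
Conditions: KOtBu, THF, 0 °C; then 4, 0 → 50 °C
Reagents that add atoms: none
Why: Horner–Wadsworth–Emmons olefination, in which the benzylic phosphonate anion adds to the non-enolisable aldehyde and the reversibly formed adduct collapses through the less crowded oxaphosphetane, placing the aryl group and the quaternary carbon trans, i.e. (E).

**Step 4**
Reactants: 5 4-chloro-2-[(1E)-3,3-dimethylhexa-1,5-dien-1-yl]-1-methoxybenzene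
Product: 7 (5E)-6-(5-chloro-2-methoxyphenyl)-4,4-dimethylhex-5-en-1-ol, via B-alkyl-9-BBN adduct 6 (not isolated)
Conditions: 9-BBN, THF, 0 °C → rt; then aq. NaOH, H2O2, 0 °C → rt
Reagents that add atoms: 9-BBN, B1C2CCCC1CCC2 (its boron and carbons stay only in 6); hydrogen peroxide, OO
Why: Hydroboration–oxidation, in which bulky 9-BBN adds anti-Markovnikov to the monosubstituted terminal alkene far faster than to the 1,2-disubstituted styrene shielded by the quaternary carbon, and alkaline peroxide replaces boron by hydroxyl.

**Step 5**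
Reactants: 7 (5E)-6-(5-chloro-2-methoxyphenyl)-4,4-dimethylhex-5-en-1-ol
Product: 8 (5E)-6-(5-chloro-2-methoxyphenyl)-4,4-dimethylhex-5-enal
Conditions: TEMPO (10 mol %), PhI(OAc)2, CH2Cl2, rt
Reagents that add atoms: none
Why: TEMPO/PhI(OAc)2 (oxoammonium) oxidation should stop at the aldehyde and leave the styrene and the anisole untouched.

**Step 6**
Reactants: 8 (5E)-6-(5-chloro-2-methoxyphenyl)-4,4-dimethylhex-5-enal; 9 ethyltriphenylphosphonium iodide
Product: 13 4-chloro-2-[(1E,6Z)-7-iodo-3,3-dimethylocta-1,6-dien-1-yl]-1-methoxybenzene, via ethylidenetriphenylphosphorane 10 (not isolated), via (1-iodoethyl)triphenylphosphonium iodide 11 (not isolated), via (1-iodoethylidene)triphenylphosphorane 12 (not isolated)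
Conditions: 9, n-BuLi, THF, 0 °C; I2, −78 °C; NaN(SiMe3)2, −20 °C; then 8, −78 → −20 °C
Reagents that add atoms: iodine, II
Why: Stork–Zhao-type Wittig olefination, in which the ethylidene ylide is iodinated and redeprotonated to the α-iodo ylide, whose kinetically controlled addition to the aldehyde at low temperature passes through the cis-oxaphosphetane and gives the alkene with iodine cis to the chain, i.e. (6Z).

**Step 7**
Reactants: 13 4-chloro-2-[(1E,6Z)-7-iodo-3,3-dimethylocta-1,6-dien-1-yl]-1-methoxybenzene
Product: 14 4-chloro-1-methoxy-2-{[(1S)-2,6,6-trimethylcyclohex-2-en-1-yl]methyl}benzene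
Conditions: Pd(OAc)2 (10 mol %), (R)-BINAP (20 mol %), HCO2Na (2 equiv, finely powdered), degassed DMF (0.02 M), 70 °C
Reagents that add atoms: none
Why: Zerovalent palladium carrying (R)-BINAP, formed from Pd(OAc)2, inserts into the C–I bond of 13 (the aryl C–Cl bond is inert to this catalyst), the (Z)-alkenylpalladium adds syn across the styrene so that C2 bonds to C1 and palladium moves to benzylic C7, and iodide/formate exchange, loss of CO2 and C–H reductive elimination turn C7 into CH2. The closest known reaction type is the enantioselective intramolecular reductive Heck cyclisation of (Z)-1-iodo-1,6-dienes with formate as hydride donor. Ring A closes in the 6-exo-trig mode, and because the tether is cis to palladium on the alkenyl unit the C2=C3 double bond can only end up inside the ring. C1 is the only stereocentre and is set in the migratory insertion by the chiral bisphosphine, which differentiates the enantiotopic faces of the (E)-styrene of an otherwise achiral substrate. Two selectivities are needed: ring closure must precede formate reduction of the alkenylpalladium, which the gem-dimethyl group at C6 (Thorpe–Ingold compression) and the sparingly soluble formate favour, and hydride delivery must precede β-hydride loss of C1–H, which η3-benzyl binding of palladium at C7 on the electron-rich anisole ring and the excess of formate favour. The 6-exo over 7-endo preference follows from the tether length and from placing palladium on the benzylic carbon.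

**Step 8**
Reactants: 15 3,5-dihydroxybenzaldehyde
Product: 16 3,5-bis[(tert-butyldimethylsilyl)oxy]benzaldehyde
Conditions: TBSCl, imidazole, DMF, rt
Reagents that add atoms: tert-butyldimethylsilyl chloride, CC(C)(C)[Si](C)(C)Cl
Why: Imidazole-promoted silylation of both phenols, with the aldehyde unaffected.

**Step 9**
Reactants: 16 3,5-bis[(tert-butyldimethylsilyl)oxy]benzaldehyde
Product: 17 1,3-bis[(tert-butyldimethylsilyl)oxy]-5-ethenylbenzene
Conditions: Ph3PCH3Br, KOtBu, THF, 0 °C; then 16, 0 °C → rt
Reagents that add atoms: methyltriphenylphosphonium bromide, C[P+](c1ccccc1)(c1ccccc1)c1ccccc1.[Br-]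
Why: Wittig methylenation, in which the preformed non-stabilised ylide adds to the aldehyde and no free alkoxide is left to attack the aryl silyl ethers.

**Step 10**
Reactants: 14 4-chloro-1-methoxy-2-{[(1S)-2,6,6-trimethylcyclohex-2-en-1-yl]methyl}benzene; 17 1,3-bis[(tert-butyldimethylsilyl)oxy]-5-ethenylbenzene
Product: 18 1,3-bis[(tert-butyldimethylsilyl)oxy]-5-[(E)-2-(4-methoxy-3-{[(1S)-2,6,6-trimethylcyclohex-2-en-1-yl]methyl}phenyl)ethenyl]benzene
Conditions: Pd2(dba)3 (2 mol %), P(t-Bu)3 (8 mol %), Cy2NMe, dioxane, 100 °C
Reagents that add atoms: none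
Why: Mizoroki–Heck coupling, in which the bulky electron-rich P(t-Bu)3 lets zerovalent palladium insert into the electron-rich aryl chloride, aryl transfer to the terminal styrene carbon and syn β-hydride elimination give the (E)-stilbene, and Cy2NMe removes HCl from the palladium hydride fast enough that the ring A olefin and C1 should be left alone.

**Step 11**
Reactants: 18 1,3-bis[(tert-butyldimethylsilyl)oxy]-5-[(E)-2-(4-methoxy-3-{[(1S)-2,6,6-trimethylcyclohex-2-en-1-yl]methyl}phenyl)ethenyl]benzene
Product: 20 5-[(E)-2-(4-hydroxy-3-{[(1S)-2,6,6-trimethylcyclohex-2-en-1-yl]methyl}phenyl)ethenyl]benzene-1,3-diol, via desilylated anisole 19 (not isolated)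
Conditions: CsF, DMF, rt; then NaSEt, 130 °C, argon; aq. NH4Cl
Reagents that add atoms: none
Why: Fluoride desilylation followed by thiolate SN2 demethylation, in which CsF cleaves the two aryl O–Si bonds at room temperature and NaSEt then attacks the methyl group of the one remaining anisole, while the basic medium keeps the ortho-phenol from adding to the ring A olefin as it would under Lewis or Brønsted acids.

**Compound list**
1 | 5-chloro-2-methoxybenzaldehyde | COc1ccc(Cl)cc1C=O | starting material
2 | (5-chloro-2-methoxyphenyl)methanol | COc1ccc(Cl)cc1CO | intermediate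
3 | diethyl [(5-chloro-2-methoxyphenyl)methyl]phosphonate | CCOP(=O)(Cc1cc(Cl)ccc1OC)OCC | intermediate
4 | 2,2-dimethylpent-4-enal | C=CCC(C)(C)C=O | starting material
5 | 4-chloro-2-[(1E)-3,3-dimethylhexa-1,5-dien-1-yl]-1-methoxybenzene | C=CCC(C)(C)/C=C/c1cc(Cl)ccc1OC | intermediate
6 | 9-[(5E)-6-(5-chloro-2-methoxyphenyl)-4,4-dimethylhex-5-en-1-yl]-9-borabicyclo[3.3.1]nonane | COc1ccc(Cl)cc1/C=C/C(C)(C)CCCB1C2CCCC1CCC2 | intermediate (not isolated)
7 | (5E)-6-(5-chloro-2-methoxyphenyl)-4,4-dimethylhex-5-en-1-ol | OCCCC(C)(C)/C=C/c1cc(Cl)ccc1OC | intermediate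
8 | (5E)-6-(5-chloro-2-methoxyphenyl)-4,4-dimethylhex-5-enal | O=CCCC(C)(C)/C=C/c1cc(Cl)ccc1OC | intermediate
9 | ethyltriphenylphosphonium iodide | CC[P+](c1ccccc1)(c1ccccc1)c1ccccc1.[I-] | starting material
10 | ethylidenetriphenylphosphorane | CC=P(c1ccccc1)(c1ccccc1)c1ccccc1 | intermediate (not isolated)
11 | (1-iodoethyl)triphenylphosphonium iodide | CC(I)[P+](c1ccccc1)(c1ccccc1)c1ccccc1.[I-] | intermediate (not isolated)
12 | (1-iodoethylidene)triphenylphosphorane | CC(I)=P(c1ccccc1)(c1ccccc1)c1ccccc1 | intermediate (not isolated)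
13 | 4-chloro-2-[(1E,6Z)-7-iodo-3,3-dimethylocta-1,6-dien-1-yl]-1-methoxybenzene | C/C(I)=C/CCC(C)(C)/C=C/c1cc(Cl)ccc1OC | intermediate
14 | 4-chloro-1-methoxy-2-{[(1S)-2,6,6-trimethylcyclohex-2-en-1-yl]methyl}benzene | CC1=CCCC(C)(C)[C@@H]1Cc1cc(Cl)ccc1OC | intermediate
15 | 3,5-dihydroxybenzaldehyde | O=Cc1cc(O)cc(O)c1 | starting material
16 | 3,5-bis[(tert-butyldimethylsilyl)oxy]benzaldehyde | O=Cc1cc(O[Si](C)(C)C(C)(C)C)cc(O[Si](C)(C)C(C)(C)C)c1 | intermediate
17 | 1,3-bis[(tert-butyldimethylsilyl)oxy]-5-ethenylbenzene | C=Cc1cc(O[Si](C)(C)C(C)(C)C)cc(O[Si](C)(C)C(C)(C)C)c1 | intermediate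
18 | 1,3-bis[(tert-butyldimethylsilyl)oxy]-5-[(E)-2-(4-methoxy-3-{[(1S)-2,6,6-trimethylcyclohex-2-en-1-yl]methyl}phenyl)ethenyl]benzene | CC1=CCCC(C)(C)[C@@H]1Cc1cc(/C=C/c2cc(O[Si](C)(C)C(C)(C)C)cc(O[Si](C)(C)C(C)(C)C)c2)ccc1OC | intermediate
19 | 5-[(E)-2-(4-methoxy-3-{[(1S)-2,6,6-trimethylcyclohex-2-en-1-yl]methyl}phenyl)ethenyl]benzene-1,3-diol (formed as its caesium phenoxide) | CC1=CCCC(C)(C)[C@@H]1Cc1cc(/C=C/c2cc(O)cc(O)c2)ccc1OC | intermediate (not isolated)
20 | 5-[(E)-2-(4-hydroxy-3-{[(1S)-2,6,6-trimethylcyclohex-2-en-1-yl]methyl}phenyl)ethenyl]benzene-1,3-diol | CC1=CCCC(C)(C)[C@@H]1Cc1cc(/C=C/c2cc(O)cc(O)c2)ccc1O | target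

**Step count.** Total: 11 steps (steps 8 and 9 are the side branch to styrene 17). Longest linear sequence: 9 steps (1–7, 10, 11).

**Steps most likely to fail**

1. Step 7. The alkenylpalladium may be reduced by formate before it cyclises, the benzylic palladium may lose the C1 hydrogen by β-hydride elimination, or the ligand may discriminate the styrene faces poorly. The fallback sets out from 13 and returns at 14. Slow addition of Bu3SnH with AIBN in toluene at 80 °C would generate the alkenyl radical at C2, which closes 6-exo onto the styrene, and the benzylic radical takes hydrogen from the stannane. This should give racemic 4-chloro-1-methoxy-2-[(2,6,6-trimethylcyclohex-2-en-1-yl)methyl]benzene F1. Preparative chromatography on a chiral stationary phase would then separate 14 from its mirror image 4-chloro-1-methoxy-2-{[(1R)-2,6,6-trimethylcyclohex-2-en-1-yl]methyl}benzene F2.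

2. Step 6. Incomplete iodination of the ylide would lead to iodine-free olefination, and the (Z)-selectivity or the conversion of the α-iodo ylide may be poor. The fallback sets out from 8 and returns at 13. Ramirez/Corey–Fuchs dibromo-olefination (CBr4, PPh3, CH2Cl2, 0 °C) would give 4-chloro-2-[(1E)-7,7-dibromo-3,3-dimethylhepta-1,6-dien-1-yl]-1-methoxybenzene F3. A trans-selective Negishi monomethylation (MeZnCl, PdCl2(DPEphos), THF) replaces the less hindered bromine anti to the chain and should give 2-[(1E,6Z)-7-bromo-3,3-dimethylocta-1,6-dien-1-yl]-4-chloro-1-methoxybenzene F4. Copper-catalysed halide exchange with retention of geometry (CuI, N,N′-dimethylethylenediamine, NaI, dioxane, 110 °C) then leads to 13. The aryl chloride is inert in all three operations.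

3. Step 10. Oxidative addition into the electron-rich aryl chloride may be slow, and during prolonged heating a palladium hydride could move the ring A double bond or the silyl ethers could be lost. The fallback sets out from 17, uses 14, and returns at 18. Cross-metathesis of 17 with vinylboronic acid pinacol ester (second-generation Hoveyda–Grubbs catalyst, CH2Cl2, 40 °C) would give 2-[(E)-2-{3,5-bis[(tert-butyldimethylsilyl)oxy]phenyl}ethenyl]-4,4,5,5-tetramethyl-1,3,2-dioxaborolane F5. Suzuki–Miyaura coupling of F5 with 14 (Pd(OAc)2, SPhos, K3PO4, toluene/H2O, 80 °C) then forms the stilbene 18 without a palladium hydride on the path. Any silyl loss is harmless, because step 11 removes these groups anyway.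

**Further compounds**
F1 | step 7 | racemic 4-chloro-1-methoxy-2-[(2,6,6-trimethylcyclohex-2-en-1-yl)methyl]benzene | CC1=CCCC(C)(C)C1Cc1cc(Cl)ccc1OC
F2 | step 7 | 4-chloro-1-methoxy-2-{[(1R)-2,6,6-trimethylcyclohex-2-en-1-yl]methyl}benzene | CC1=CCCC(C)(C)[C@H]1Cc1cc(Cl)ccc1OC
F3 | step 6 | 4-chloro-2-[(1E)-7,7-dibromo-3,3-dimethylhepta-1,6-dien-1-yl]-1-methoxybenzene | BrC(Br)=CCCC(C)(C)/C=C/c1cc(Cl)ccc1OC
F4 | step 6 | 2-[(1E,6Z)-7-bromo-3,3-dimethylocta-1,6-dien-1-yl]-4-chloro-1-methoxybenzene | C/C(Br)=C/CCC(C)(C)/C=C/c1cc(Cl)ccc1OC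
F5 | step 10 | 2-[(E)-2-{3,5-bis[(tert-butyldimethylsilyl)oxy]phenyl}ethenyl]-4,4,5,5-tetramethyl-1,3,2-dioxaborolane | CC1(C)OB(/C=C/c2cc(O[Si](C)(C)C(C)(C)C)cc(O[Si](C)(C)C(C)(C)C)c2)OC1(C)C
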